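The cycloheptene ring is made by two-carbon ring expansion of a diquinane. The C6–C7 unit, which in the target lies between the ring-fusion carbon C5 and the methyl-bearing C8, is brought in as a vinylsilane tethered to the tertiary C4 oxygen of a bicyclo[3.3.0]octenone; this oxygen sits on the same face of the cyclopentane ring as the angular methyl. An intramolecular enone–alkene [2+2] photocycloaddition then forms C5–C6 and C7–C8 in one operation and stores strain in a cyclobutane with three contiguous quaternary carbons. Radical scission of the C5–C8 bond opens the seven-membered ring with the C8=C9 alkene in place, and oxidation of the C6–Si bond gives the C6 oxygen.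

Key step: step 8

Remark on numbering: daucane numbering is used for all intermediates. C1 is the quaternary ring-fusion carbon with methyl C15; C4 is the carbinol carbon with isopropyl; C5 is the ring-fusion CH; C8 carries methyl C14; C6 and C10 carry the ester oxygens. Ring 1 is the diquinane ring C1–C5–C8–C9–C10, ring 2 is the cyclopentane C1–C2–C3–C4–C5, and β is the face of C15.

Step 1
Reactants: 1 3-ethoxycyclopent-2-en-1-one; 2 2-(2-bromoethyl)-2-methyl-1,3-dioxolane
Product: 5 3-[2-(2-methyl-1,3-dioxolan-2-yl)ethyl]cyclopent-2-en-1-one, via Grignard reagent 3 (not isolated), via magnesium alkoxide adduct 4 (not isolated)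
Conditions: Mg, THF, 30 °C; then 1, THF, 0 °C; then 1 M HCl, 0 °C, 10 min
Reagents that add atoms: water (O)
Why: Stork–Danheiser sequence, in which 1,2-addition of the Grignard reagent to the vinylogous ester and brief cold acid hydrolysis should transpose the carbonyl and give the 3-substituted enone with the dioxolane intact; no stereocentre is formed.

Step 2
Reactants: 5 3-[2-(2-methyl-1,3-dioxolan-2-yl)ethyl]cyclopent-2-en-1-one
Product: 6 (R)-3-methyl-3-[2-(2-methyl-1,3-dioxolan-2-yl)ethyl]cyclopentan-1-one
Conditions: Me3Al, Cu(O2CC4H3S) (copper thiophene-2-carboxylate, 2 mol%), chiral BINOL-derived phosphoramidite with a bis(1-phenylethyl)amino group (4 mol%), Et2O, −30 °C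
Reagents that add atoms: trimethylaluminium (C[Al](C)C)
Why: Copper-catalysed asymmetric conjugate addition of a trialkylaluminium to a β-substituted cyclopentenone should create the quaternary stereocentre C1, its sense being fixed by the chiral ligand (the ligand enantiomer that delivers the R ketone is used).

Step 3
Reactants: 6 (R)-3-methyl-3-[2-(2-methyl-1,3-dioxolan-2-yl)ethyl]cyclopentan-1-one
Product: 8 (5S)-2,5-dimethylbicyclo[3.3.0]oct-1-en-8-one, via diketone 7 (not isolated)
Conditions: 2 M HCl, THF, 25 °C; then KOH, MeOH, 60 °C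
Reagents that add atoms: none
Why: Ketal hydrolysis followed by intramolecular aldol condensation of the 1,6-diketone; only attack of the ring α-carbon C5 on the side-chain ketone can dehydrate to a conjugated enone (the other aldol modes end at bridgehead carbinols and revert), and C1 is not touched.

Step 4
Reactants: 8 (5S)-2,5-dimethylbicyclo[3.3.0]oct-1-en-8-one
Product: 9 (5S,8R)-2,5-dimethyl-8-(propan-2-yl)bicyclo[3.3.0]oct-1-en-8-ol
Conditions: iPrMgCl, CeCl3 (anhydrous), THF, −78 to 0 °C
Reagents that add atoms: isopropylmagnesium chloride (CC(C)[Mg]Cl)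
Why: 1,2-Addition of an organocerium reagent, which suppresses enolisation and conjugate addition, should occur on the α-face, anti to the angular methyl C15 that stands nearly perpendicular over ring 2, so that the C4 hydroxyl comes out cis to C15.

Step 5
Reactants: 9 (5S,8R)-2,5-dimethyl-8-(propan-2-yl)bicyclo[3.3.0]oct-1-en-8-ol; 10 chloro(dimethyl)vinylsilane
Product: 11 dimethyl(vinyl)silyl ether of 9
Conditions: imidazole, DMAP (cat.), DMF, 40 °C
Reagents that add atoms: none
Why: Silylation of the tertiary allylic alcohol with a small chlorosilane installs the future C6 and C7 as a temporary silicon-tethered vinyl group; no stereocentre changes.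

Step 6
Reactants: 11 dimethyl(vinyl)silyl ether of 9
Product: 12 8-{[dimethyl(vinyl)silyl]oxy}-2,5-dimethyl-8-(propan-2-yl)bicyclo[3.3.0]oct-1-en-3-one
Conditions: Rh2(C6H10NO)4 (dirhodium tetracaprolactamate, 1 mol%), tBuOOH (70% aq.), K2CO3, CH2Cl2, 25 °C
Reagents that add atoms: tert-butyl hydroperoxide (CC(C)(C)OO)
Why: Catalytic allylic C–H oxidation by tert-butylperoxyl radicals should convert the only ring allylic methylene (C9) into the ketone, the other allylic positions being quaternary or a primary methyl, and so create the cyclopentenone chromophore.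

Step 7
Reactants: 12 8-{[dimethyl(vinyl)silyl]oxy}-2,5-dimethyl-8-(propan-2-yl)bicyclo[3.3.0]oct-1-en-3-one
Product: 14 10α-(tert-butyldimethylsilyloxy) enone (OTBS at C10 trans to methyl C15), via silyl dienol ether 13 (not isolated)
Conditions: TBSOTf, Et3N, CH2Cl2, 0 °C; then mCPBA, NaHCO3, CH2Cl2, −20 °C
Reagents that add atoms: tert-butyldimethylsilyl triflate (CC(C)(C)[Si](C)(C)OS(=O)(=O)C(F)(F)F); 3-chloroperoxybenzoic acid (OOC(=O)c1cccc(Cl)c1)
Why: Rubottom oxidation, in which the ketone can enolise only towards C10 and the peracid should attack the silyl dienol ether anti to the adjacent angular methyl C15, the silyl group then migrating to the new oxygen to give the 10α-silyloxy ketone directly.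

Step 8
Reactants: 14 10α-(tert-butyldimethylsilyloxy) enone
Product: 15 tetracyclic photoadduct (cyclobutane C5–C6–C7–C8 on the β-face; oxasilolane C4–O–SiMe2–C6; C9 ketone; 10α-OTBS)
Conditions: hν (350 nm, Pyrex), degassed CH2Cl2 (5 mM), 0 °C
Reagents that add atoms: none
Why: Excitation of the cyclopentenone gives the triplet enone, whose β-carbon C5 bonds first to the silicon-bearing vinyl carbon C6, and the resulting 1,4-diradical collapses by C7–C8 bond formation. The closest known reaction type is the intramolecular enone–alkene [2+2] photocycloaddition through a temporary silicon tether. The five-membered oxasilolane closes in the 5-exo sense at C5 (rule of five) and the cyclobutane closes by 1,4-diradical recombination, so the straight adduct and not the crossed one is expected. C5 and C8 become quaternary with the cyclobutane cis-fused on the face of the O4 tether, which is also the only face that keeps rings 1 and 2 cis-fused, and C6 is fixed because silicon must lie on the C4 side of the cyclobutane in the cis-fused oxasilolane. The step needs head-to-tail regiochemistry (C6 to C5, C7 to C8) and a single enone face, and both are secured by the three-atom C4–O–Si tether. The strain and the three contiguous quaternary carbons C1, C5 and C8 stored here drive the later scission of the C5–C8 bond.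

Step 9
Reactants: 15 tetracyclic photoadduct
Product: 16 C9 carbinol of the photoadduct (epimer mixture at C9)
Conditions: NaBH4, MeOH/CH2Cl2, 0 °C
Reagents that add atoms: none
Why: Borohydride reduction of the cyclopentanone; the configuration of the new carbinol C9 is of no consequence (the mixture is carried on) because C9 becomes a radical and then sp2 in step 11.

Step 10
Reactants: 16 C9 carbinol of the photoadduct
Product: 17 C9 O-(imidazol-1-ylthiocarbonyl) derivative of 16
Conditions: 1,1'-thiocarbonyldiimidazole, DMAP (cat.), ClCH2CH2Cl, 70 °C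
Reagents that add atoms: 1,1'-thiocarbonyldiimidazole (S=C(n1ccnc1)n1ccnc1)
Why: Neutral thioacylation prepares the Barton–McCombie precursor without forming an alkoxide, which avoids migration of the neighbouring silyl group from O10 to O9.

Step 11
Reactants: 17 C9 O-(imidazol-1-ylthiocarbonyl) derivative of 16
Product: 18 ring-expanded 5αH-daucane (C8=C9 alkene; oxasilolane C4β–O–SiMe2–C6α; 10α-OTBS)
Conditions: Bu3SnH (slow addition), AIBN, toluene, 100 °C
Reagents that add atoms: none
Why: Barton–McCombie generation of the C9 cyclobutylcarbinyl radical should be followed by β-scission of the C5–C8 bond (the cyclobutane bond between two quaternary carbons, giving a tertiary radical), a radical two-carbon ring expansion that creates the C8=C9 alkene; the C5 radical, held at the junction of ring 2 and the oxasilolane, should take hydrogen on the α-face so that these two five-membered rings stay cis-fused, which sets H5 trans to C15.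

Step 12
Reactants: 18 ring-expanded 5αH-daucane
Product: 19 10α-(tert-butyldimethylsilyloxy)daucan-8-ene-4β,6α-diol
Conditions: H2O2 (30% aq.), KF, KHCO3, THF/MeOH, 40 °C
Reagents that add atoms: hydrogen peroxide (OO)
Why: Tamao–Fleming oxidation of the cyclic alkoxysilane replaces silicon at C6 by hydroxyl with retention and frees the C4 hydroxyl.

Step 13
Reactants: 19 10α-(tert-butyldimethylsilyloxy)daucan-8-ene-4β,6α-diol; 20 4-acetoxybenzoyl chloride
Product: 21 6-O-(4-acetoxybenzoyl) derivative of 19
Conditions: pyridine, DMAP (cat.), CH2Cl2, 0 to 25 °C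
Reagents that add atoms: none
Why: Acylation should discriminate the secondary C6 hydroxyl from the tertiary, hindered C4 hydroxyl.

Step 14
Reactants: 21 6-O-(4-acetoxybenzoyl) derivative of 19
Product: 22 4β,10α-dihydroxydaucan-8-en-6α-yl 4-acetoxybenzoate
Conditions: HF·pyridine, pyridine, THF, 0 to 25 °C
Reagents that add atoms: none
Why: Buffered acidic fluoride cleaves the alkyl silyl ether while the phenolic acetate, the benzoate and the tertiary alcohol should be untouched.

Step 15
Reactants: 22 4β,10α-dihydroxydaucan-8-en-6α-yl 4-acetoxybenzoate; 23 angelic acid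
Product: 25 10α-angeloyloxy-4β-hydroxydaucan-8-en-6α-yl 4-acetoxybenzoate, via mixed anhydride 24 (not isolated)
Conditions: 23, 2,4,6-trichlorobenzoyl chloride, Et3N, toluene, 25 °C; then 22, 75 °C
Reagents that add atoms: none
Why: Yamaguchi-type esterification through the mixed anhydride, run without DMAP, should acylate the secondary allylic C10 hydroxyl with retention of the Z geometry of the angelate, while the tertiary C4 hydroxyl does not react.

Step 16
Reactants: 25 10α-angeloyloxy-4β-hydroxydaucan-8-en-6α-yl 4-acetoxybenzoate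
Product: 26 target (1S,4R,5S,6S,10R)-10-angeloyloxy-4-hydroxydaucan-8-en-6-yl 4-hydroxybenzoate
Conditions: NH4OAc, MeOH/H2O, 25 °C
Reagents that add atoms: none
Why: Aryl acetates are cleaved far faster than alkyl benzoates and α,β-unsaturated esters under neutral ammonium acetate catalysis, so only the phenol should be released.

Compound list
1 | 3-ethoxycyclopent-2-en-1-one | CCOC1=CC(=O)CC1 | starting material
2 | 2-(2-bromoethyl)-2-methyl-1,3-dioxolane | CC1(CCBr)OCCO1 | starting material
3 | [2-(2-methyl-1,3-dioxolan-2-yl)ethyl]magnesium bromide | CC1(CC[Mg]Br)OCCO1 | intermediate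
4 | bromomagnesium 3-ethoxy-1-[2-(2-methyl-1,3-dioxolan-2-yl)ethyl]cyclopent-2-en-1-olate | CCOC1=CC(CCC2(C)OCCO2)(O[Mg]Br)CC1 | intermediate
5 | 3-[2-(2-methyl-1,3-dioxolan-2-yl)ethyl]cyclopent-2-en-1-one | O=C1C=C(CCC2(C)OCCO2)CC1 | intermediate
6 | (R)-3-methyl-3-[2-(2-methyl-1,3-dioxolan-2-yl)ethyl]cyclopentan-1-one | O=C1C[C@](CCC2(C)OCCO2)(C)CC1 | intermediate
7 | (S)-3-methyl-3-(3-oxobutyl)cyclopentan-1-one | O=C1C[C@](CCC(C)=O)(C)CC1 | intermediate
8 | (5S)-2,5-dimethylbicyclo[3.3.0]oct-1-en-8-one (C4 ketone, C5=C8 alkene, C1 quaternary) | C1CC(C)=C2[C@]1(C)CCC2=O | intermediate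
9 | (5S,8R)-2,5-dimethyl-8-(propan-2-yl)bicyclo[3.3.0]oct-1-en-8-ol (C4 hydroxyl cis to the angular methyl C15) | C1CC(C)=C2[C@]1(C)CC[C@@]2(O)C(C)C | intermediate
10 | chloro(dimethyl)vinylsilane | C=C[Si](C)(C)Cl | starting material
11 | dimethyl(vinyl)silyl ether of 9 | C1CC(C)=C2[C@]1(C)CC[C@@]2(O[Si](C)(C)C=C)C(C)C | intermediate
12 | 8-{[dimethyl(vinyl)silyl]oxy}-2,5-dimethyl-8-(propan-2-yl)bicyclo[3.3.0]oct-1-en-3-one (C9 ketone; silyloxy cis to C15) | C1C(=O)C(C)=C2[C@]1(C)CC[C@@]2(O[Si](C)(C)C=C)C(C)C | intermediate
13 | tert-butyldimethylsilyl dienol ether of 12 (C9–OTBS, C9=C10) | C1=C(O[Si](C)(C)C(C)(C)C)C(C)=C2[C@]1(C)CC[C@@]2(O[Si](C)(C)C=C)C(C)C | intermediate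
14 | 10α-(tert-butyldimethylsilyloxy) enone: 12 with OTBS at C10, trans to methyl C15 | CC(C)(C)[Si](C)(C)O[C@@H]1C(=O)C(C)=C2[C@]1(C)CC[C@@]2(O[Si](C)(C)C=C)C(C)C | intermediate
15 | tetracyclic photoadduct: cyclobutane C5–C6–C7–C8 cis-fused on the β-face, oxasilolane C4–O–SiMe2–C6, C9 ketone, 10α-OTBS, methyl C14 α | CC(C)(C)[Si](C)(C)O[C@@H]1C(=O)[C@@]3(C)C[C@H]([Si]4(C)C)[C@]23[C@]1(C)CC[C@@]2(O4)C(C)C | intermediate
16 | C9 carbinol of 15 (epimer mixture at C9) | CC(C)(C)[Si](C)(C)O[C@@H]1C(O)[C@@]3(C)C[C@H]([Si]4(C)C)[C@]23[C@]1(C)CC[C@@]2(O4)C(C)C | intermediate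
17 | C9 O-(imidazol-1-ylthiocarbonyl) derivative of 16 | CC(C)(C)[Si](C)(C)O[C@@H]1C(OC(=S)n5ccnc5)[C@@]3(C)C[C@H]([Si]4(C)C)[C@]23[C@]1(C)CC[C@@]2(O4)C(C)C | intermediate
18 | ring-expanded 5αH-daucane: C8=C9 alkene, oxasilolane C4β–O–SiMe2–C6α, 10α-OTBS | CC(C)(C)[Si](C)(C)O[C@@H]1C=C(C)C[C@H]([Si]3(C)C)[C@@H]2[C@]1(C)CC[C@@]2(O3)C(C)C | intermediate
19 | 10α-(tert-butyldimethylsilyloxy)daucan-8-ene-4β,6α-diol (5αH) | CC(C)(C)[Si](C)(C)O[C@@H]1C=C(C)C[C@H](O)[C@@H]2[C@]1(C)CC[C@@]2(O)C(C)C | intermediate
20 | 4-acetoxybenzoyl chloride | CC(=O)Oc1ccc(cc1)C(Cl)=O | starting material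
21 | 6-O-(4-acetoxybenzoyl) derivative of 19 | CC(C)(C)[Si](C)(C)O[C@@H]1C=C(C)C[C@H](OC(=O)c3ccc(OC(C)=O)cc3)[C@@H]2[C@]1(C)CC[C@@]2(O)C(C)C | intermediate
22 | 4β,10α-dihydroxydaucan-8-en-6α-yl 4-acetoxybenzoate | O[C@@H]1C=C(C)C[C@H](OC(=O)c3ccc(OC(C)=O)cc3)[C@@H]2[C@]1(C)CC[C@@]2(O)C(C)C | intermediate
23 | angelic acid, (Z)-2-methylbut-2-enoic acid | C/C=C(/C)C(O)=O | starting material
24 | angelic 2,4,6-trichlorobenzoic anhydride | C/C=C(/C)C(=O)OC(=O)c1c(Cl)cc(Cl)cc1Cl | intermediate
25 | 10α-angeloyloxy-4β-hydroxydaucan-8-en-6α-yl 4-acetoxybenzoate | C/C=C(/C)C(=O)O[C@@H]1C=C(C)C[C@H](OC(=O)c3ccc(OC(C)=O)cc3)[C@@H]2[C@]1(C)CC[C@@]2(O)C(C)C | intermediate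
26 | (1S,4R,5S,6S,10R)-10-angeloyloxy-4-hydroxydaucan-8-en-6-yl 4-hydroxybenzoate | C/C=C(/C)C(=O)O[C@@H]1C=C(C)C[C@H](OC(=O)c2ccc(O)cc2)[C@@H]2[C@]1(C)CC[C@@]2(O)C(C)C | target

Total step count: 16. Longest linear sequence: 16 steps (from 1 to 26).

Steps most likely to fail

Step 11. The C9 radical may be reduced before it opens, or β-scission may take the exocyclic C7–C8 bond, which overlaps better with the radical orbital, instead of the ring-fusion C5–C8 bond. The fallback sets out from 16 and opens the ring by a polar route. Mesylation (MsCl, Et3N) gives the C9 mesylate F1. Buffered solvolysis (2,6-lutidine, hexafluoroisopropanol) should let the C6–Si bond act as electrofuge in a silicon-assisted Grob-type fragmentation, giving after mild basic work-up the 5(6),8(9)-diene with free C4 hydroxyl F2. Hydroboration–oxidation (BH3·THF, then NaOH/H2O2) of the C5=C6 alkene on the α-face, anti to C15, should add H to C5 and OH to C6 in a syn sense. The C8=C9 alkene is deactivated by the allylic silyloxy group. The fallback comes back to the route at 19.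

Step 8. The excited enone may be lost to cleavage reactions of the α-silyloxy ketone chromophore, or capture by the tethered vinyl group may be slow at the crowded C5. The fallback changes the order of events and sets out from 12. Irradiation under the same conditions gives the cyclobutane ketone without C10 oxygen F3. TBSOTf/Et3N gives its silyl enol ether F4, which can form only towards C10. Rubottom oxidation with mCPBA then installs the 10α-silyloxy group on the face away from C15 and the cyclobutane. The fallback comes back to the route at 15.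

Step 4. The branched organometallic may enolise the ketone or reduce it by β-hydride transfer instead of adding. The fallback sets out from 8 and builds the isopropyl group in two operations. Addition of isopropenylmagnesium bromide/CeCl3, a smaller sp2 nucleophile without β-hydrogen, from the same α-face gives the isopropenyl carbinol F5. Hydrogenation with RhCl(PPh3)3/H2 should saturate only the 1,1-disubstituted alkene and leave the tetrasubstituted C5=C8 alkene. The fallback comes back to the route at 9.

Further compounds
F1 | step 11 | C9 mesylate of 16 | CC(C)(C)[Si](C)(C)O[C@@H]1C(OS(C)(=O)=O)[C@@]3(C)C[C@H]([Si]4(C)C)[C@]23[C@]1(C)CC[C@@]2(O4)C(C)C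
F2 | step 11 | 10α-(tert-butyldimethylsilyloxy)dauca-5,8-dien-4β-ol | CC(C)(C)[Si](C)(C)O[C@@H]1C=C(C)CC=C2[C@]1(C)CC[C@@]2(O)C(C)C
F3 | step 8 | photoadduct of 12 (cyclobutane ketone without C10 oxygen) | C1C(=O)[C@@]3(C)C[C@H]([Si]4(C)C)[C@]23[C@]1(C)CC[C@@]2(O4)C(C)C
F4 | step 8 | tert-butyldimethylsilyl enol ether of F3 (C9–OTBS, C9=C10) | C1=C(O[Si](C)(C)C(C)(C)C)[C@@]3(C)C[C@H]([Si]4(C)C)[C@]23[C@]1(C)CC[C@@]2(O4)C(C)C
F5 | step 4 | (5S,8R)-2,5-dimethyl-8-(prop-1-en-2-yl)bicyclo[3.3.0]oct-1-en-8-ol | C1CC(C)=C2[C@]1(C)CC[C@@]2(O)C(C)=C
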